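A reciprocal minute is a chance per minute, and in that unit we follow a single molecule of starting material through these flasks.

    starting material + target → side product (k1 = 2.98 M⁻¹ min⁻¹, Ea1 = 68.0 kJ mol⁻¹)
    starting material + protic impurity → quenched substrate (k2 = 2.65 M⁻¹ min⁻¹, Ea2 = 60.0 kJ mol⁻¹)
    starting material + partner + catalyst → catalyst + target (k3 = 1.07 × 10⁵ M⁻² min⁻¹, Ea3 = 38.0 kJ mol⁻¹)
    crystals ⇌ target, rate k4*(cs4 - [target]) while solid is left; crystals form when [target] > cs4 (cs4 = 5.0 mM, k4 = 0.252 min⁻¹)
    (constants at 80 °C)

| setting | red | blue | violet | teal | amber | green |
|---|---|---|---|---|---|---|
| starting material | 10 mM (fed, over 80 min) | 10 mM (fed, over 8.0 min) | 10 mM (fed, over 80 min) | 10 mM | 10 mM | 10 mM |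
| partner | 5.00 mM | 5.00 mM | 5.00 mM | 5.00 mM | 5.00 mM (fed, over 80 min) | 5.00 mM |
| protic impurity | 10.0 mM | 10.0 mM | 10.0 mM | 10.0 mM | 10.0 mM | 10.0 mM |
| catalyst | 100 µM | 100 µM | 100 µM | 100 µM | 100 µM | 100 µM |
| time | 2.0 h | 2.0 h | 2.0 h | 2.0 h | 2.0 h | 2.0 h |
| remark | the addition at 50 °C, then warmed to 80 °C; the feed brings no volume worth counting | all else is in the flask from the start; the feed brings no volume worth counting | all else is in the flask from the start; the feed brings no volume worth counting | everything together at the start | all else is in the flask from the start; the feed brings no volume worth counting | everything together at the start at 50 °C, warmed to 80 °C at 80 min |
| temperature |  | 80 °C | 80 °C | 80 °C | 80 °C |  |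

- percentages count the starting material that a species holds: one side product counts as two
- target is meant together with its crystals
- solid, in amounts per volume of the solution: crystals
- the list of constants is for 80 °C, to be carried to other temperatures by the activation energies

- which flask leads in amount of target, in percent of the starting material charged ("all alike" within 1.5 percentage points) (red / blue / violet / teal / amber / green / all alike)
- how much target is there at the end, in percent of the starting material charged: red
- how much target is there at the end, in percent of the starting material charged: blue
- how much target is there at the end, in percent of the starting material charged: violet
- how much target is there at the end, in percent of the starting material charged: teal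
- how much target is there at the end, in percent of the starting material charged: amber
- how much target is there at the end, in percent of the starting material charged: green

A molecule of starting material stands at a fork. In teal at the start, the coupling claims it at 0.0535 min⁻¹ and the protic impurity at 0.0265 min⁻¹, so the coupling is twice as likely. Both chances shrink as partner and impurity are used up, but c(starting material) stands in both rates and cancels from their ratio. The catalyst leaves the coupling unchanged, so c(catalyst) holds.

What remains is the fork constant, a selectivity factor: the coupling's rate constant times c(catalyst), divided by the quench's rate constant, 4.04. With partner and impurity charged at the start and the temperature held, the fraction of partner left equals the fraction of impurity left raised to this power. The feed of starting material does not enter, and the side step touches neither reagent. Amber, whose partner is fed, lies outside the rule.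

Now the ladder of times at 80 °C, each a half-life of starting material by one step, with partner and impurity as charged. The quick feed takes 8.0 min, less than the coupling's half-life of 13.0 min, so blue should look like teal. The quench follows at 26.2 min. The side step is slower still, 46.5 min even with target at its ceiling. The slow feed of 80 min outlasts all of these, and the run ends at 120 min. The ceiling on target is the partner charge, 5.00 mM, which is the solubility 5.0 mM itself, so we expect no crystals.

Cooling to 50 °C raises the fork constant to 8.10. We have not reckoned what the side step takes, so we stop at an ordering: blue, violet and teal together, with red and green above them, and no choice between those two.

The forecast goes one step further and names green. It gives red 31.8 %, blue 30.2 %, violet 30.4 %, teal 30.1 %, amber 23 % and green 33.2 %, holding that at 80 °C “feeding the starting material barely changes the outcome”.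

The simulation gives red 31.8 %, blue 30.1 %, violet 30.4 %, teal 30.1 %, amber 23.0 % and green 33.3 %, with green leading as forecast. Teal ends with 59 % of its impurity left, which raised to the fork constant 4.04 gives 11.9 % of the partner, against 12 % in the flask. Violet, fed over 80 min and still holding 6.0 % of its starting material, ends with 62 % of its impurity, which gives 14.1 % of the partner, against 14 % in the flask.

The constants were set for the occasion; the rest is arithmetic.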